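**Retrosynthetic overview**

- The five phenols come from benzyl ethers (final hydrogenolysis). The ketone C–C bond to ring D is cut back to an aryl bromide (bromine–lithium exchange, Weinreb amide); this bromine is carried on ring D from step 1, so the acyl group cannot go to ring A.
- The C2–aryl bond (ring B) is cut to a cyclic oxocarbenium ion from a 2-ethoxychroman and an arylzinc chloride, which adds trans to the C4 aryl group.
- Ring C is cut by a retro-(4+2). C4 is a diarylmethine on ring A ortho to the ring oxygen O1, so C4 (methide carbon carrying ring D) and O1 (carbonyl oxygen) are the two ends of an ortho-quinone methide of ring A. The C3–C2 unit between them is ethyl vinyl ether, and a chiral phosphoric acid sets C4 while C3–C4 and O1–C2 form.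
- The quinone methide comes from a racemic ortho-hydroxybenzhydrol, made by adding a lithiated bromo-tris(benzyloxy)benzene to 4-(benzyloxy)-2-hydroxybenzaldehyde.
- Rings A, B and D are bought as benzene rings; ring C is the only ring built, and it is built in the key step.

Key step: step 3

Assumption: the (R) enantiomer of the phosphoric acid is written in step 3; which enantiomer gives the (4R) configuration is settled in a test run, and the antipode is taken if the sense of induction is the opposite.
Assumption: 9 is drawn as the 2,4-cis (endo) acetal; its C2 epimer is carried along, because C2 becomes planar in step 5.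

**Route**

Step 1
Reactants: 1 1,3,5-tris(benzyloxy)benzene
Product: 2 1,3,5-tris(benzyloxy)-2,4-dibromobenzene
Conditions: NBS (2.05 equiv), CH2Cl2, 0 °C to rt, dark
Reagents that add atoms: N-bromosuccinimide, O=C1CCC(=O)N1Br
Why: Electrophilic aromatic bromination of a ring in which every free position is activated by two ortho and one para benzyloxy group, and two equivalents of NBS should stop at the dibromide because the last position is then deactivated and flanked on both sides.

Step 2
Reactants: 2 1,3,5-tris(benzyloxy)-2,4-dibromobenzene; 3 4-(benzyloxy)-2-hydroxybenzaldehyde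
Product: 6 rac-[4-(benzyloxy)-2-hydroxyphenyl][2,4,6-tris(benzyloxy)-3-bromophenyl]methanol, via aryllithium 4 (not isolated), via sodium phenolate 5 (not isolated)
Conditions: 2, n-BuLi (1.0 equiv), THF, −78 °C; 3, NaH (1.05 equiv), THF, 0 °C; phenolate added to the aryllithium, −78 to −20 °C; cold aq NH4Cl; chromatography on Et3N-treated silica
Reagents that add atoms: none
Why: Bromine–lithium exchange with one equivalent of n-BuLi at −78 °C should exchange one bromine only and outrun benzylic deprotonation, and the aryllithium then undergoes 1,2-addition to the aldehyde of the pre-formed phenolate to give the racemic carbinol, whose configuration is lost in step 3.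

Step 3
Reactants: 6 rac-[4-(benzyloxy)-2-hydroxyphenyl][2,4,6-tris(benzyloxy)-3-bromophenyl]methanol; 7 ethyl vinyl ether
Product: 9 (2R,4R)-7-(benzyloxy)-4-[2,4,6-tris(benzyloxy)-3-bromophenyl]-2-ethoxy-3,4-dihydro-2H-chromene, via ortho-quinone methide 8 (not isolated)
Conditions: 7 (5 equiv), (R)-3,3'-bis(2,4,6-triisopropylphenyl)-1,1'-binaphthyl-2,2'-diyl hydrogen phosphate (10 mol%), 4 Å molecular sieves, toluene, −40 to −20 °C
Reagents that add atoms: none
Why: The phosphoric acid protonates the benzylic hydroxyl of 6, water leaves (helped by the three benzyloxy groups of ring D and the para-benzyloxy group of ring A) and the ortho-quinone methide 8 is held by a hydrogen bond or ion pair between its oxygen and the chiral phosphate. The unsubstituted carbon of ethyl vinyl ether attacks the methide carbon (C3–C4) and the ring A oxygen captures the developing oxocarbenium carbon (O1–C2) in a concerted, asynchronous inverse-electron-demand oxa-Diels–Alder reaction; the closest known reaction type is the chiral-phosphoric-acid-catalysed (4+2) cycloaddition of ortho-quinone methides generated in situ from ortho-hydroxybenzhydrols with electron-rich alkenes. Ring C is closed by this (4+2) cycloaddition, both new bonds forming in the one event, and ring A regains its aromaticity. C4 is set by the catalyst, whose 2,4,6-triisopropylphenyl groups cover one face of the planar methide carbon; C2 is expected mainly cis to C4 from the endo transition state, but its configuration is lost in step 5. The step needs enantiofacial selectivity at C4 and head-to-tail regiochemistry: the latter follows from the polarity of the enol ether, the former is helped by the two ortho benzyloxy groups of ring D, which turn that ring out of the quinone methide plane and give the catalyst pocket a large, rigid group to read.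

Step 4
Reactants: 10 1-(benzyloxy)-4-bromobenzene
Product: 12 [4-(benzyloxy)phenyl]zinc chloride, via arylmagnesium bromide 11 (not isolated)
Conditions: Mg, THF, 40 °C; ZnCl2 (1.0 equiv), THF, 0 °C to rt; THF largely removed, residue taken up in CH2Cl2, used directly
Reagents that add atoms: zinc chloride, Cl[Zn]Cl
Why: Grignard formation followed by transmetalation with one equivalent of ZnCl2 gives the arylzinc chloride, so that each molecule of 10 supplies one transferable aryl group, and the reagent, kept together with the magnesium halide formed beside it, is a mild aryl donor that tolerates the Lewis acid and the aryl bromide of step 5.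

Step 5
Reactants: 9 (2R,4R)-7-(benzyloxy)-4-[2,4,6-tris(benzyloxy)-3-bromophenyl]-2-ethoxy-3,4-dihydro-2H-chromene; 12 [4-(benzyloxy)phenyl]zinc chloride
Product: 14 (2S,4R)-7-(benzyloxy)-2-[4-(benzyloxy)phenyl]-4-[2,4,6-tris(benzyloxy)-3-bromophenyl]-3,4-dihydro-2H-chromene, via oxocarbenium ion 13 (not isolated)
Conditions: 12 (2 equiv), BF3·OEt2 (2.5 equiv, added last), CH2Cl2, −78 to −30 °C; cold aq NH4Cl
Reagents that add atoms: none
Why: Lewis-acid-promoted substitution at the acetal carbon, in which BF3·OEt2 removes ethoxide to give the cyclic oxocarbenium ion 13 and the arylzinc chloride (arylzinc halides arylate even the less electrophilic iminium ions) adds along the axial trajectory on the face anti to the C4 aryl group (the 1,3-trans preference of six-membered oxocarbenium ions with a carbon substituent at that position, avoiding a 1,3-diaxial clash), so that C2 is set trans to C4 by the substrate while the aryl bromide is untouched.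

Step 6
Reactants: 15 9-phenylnonanoic acid
Product: 16 N-methoxy-N-methyl-9-phenylnonanamide
Conditions: CDI (1.1 equiv), CH2Cl2, rt; MeNHOMe·HCl (1.2 equiv), rt
Reagents that add atoms: N,O-dimethylhydroxylamine hydrochloride, CNOC.Cl
Why: Amide coupling through the acyl imidazolide, from which N,O-dimethylhydroxylamine displaces imidazole to give the Weinreb amide.

Step 7
Reactants: 14 (2S,4R)-7-(benzyloxy)-2-[4-(benzyloxy)phenyl]-4-[2,4,6-tris(benzyloxy)-3-bromophenyl]-3,4-dihydro-2H-chromene; 16 N-methoxy-N-methyl-9-phenylnonanamide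
Product: 19 1-{2,4,6-tris(benzyloxy)-3-[(2S,4R)-7-(benzyloxy)-2-[4-(benzyloxy)phenyl]-3,4-dihydro-2H-chromen-4-yl]phenyl}-9-phenylnonan-1-one, via aryllithium 17 (not isolated), via lithium hemiaminal alkoxide 18 (not isolated)
Conditions: n-BuLi (1.1 equiv), THF, −78 °C; 16 (1.5 equiv), −78 to 0 °C; aq NH4Cl
Reagents that add atoms: none
Why: Bromine–lithium exchange at the only aryl bromide puts the nucleophile on exactly the ring D carbon that bears the acyl group in the target, and the Weinreb ketone synthesis stops at the ketone because the chelated adduct 18 survives until work-up, with no stereocentre formed and C2 and C4 left alone at −78 °C.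

Step 8
Reactants: 19 1-{2,4,6-tris(benzyloxy)-3-[(2S,4R)-7-(benzyloxy)-2-[4-(benzyloxy)phenyl]-3,4-dihydro-2H-chromen-4-yl]phenyl}-9-phenylnonan-1-one
Product: 20 (+)-myristinin D
Conditions: H2 (1 atm), Pd/C (10 wt%), EtOAc/MeOH, rt
Reagents that add atoms: none
Why: Catalytic hydrogenolysis removes the five benzyl aryl ethers, while the 2,4,6-trihydroxyaryl ketone (a vinylogous acid) resists reduction and the C2–O1 ether of a flavan is expected to survive these neutral conditions, so C2 and C4 are unchanged.

**Compound list**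

1 | 1,3,5-tris(benzyloxy)benzene | c1ccccc1COc1cc(OCc2ccccc2)cc(OCc2ccccc2)c1 | starting material
2 | 1,3,5-tris(benzyloxy)-2,4-dibromobenzene | Brc1c(OCc2ccccc2)cc(OCc2ccccc2)c(Br)c1OCc1ccccc1 | intermediate
3 | 4-(benzyloxy)-2-hydroxybenzaldehyde | O=Cc1ccc(OCc2ccccc2)cc1O | starting material
4 | [2,4,6-tris(benzyloxy)-3-bromophenyl]lithium (not isolated) | [Li]c1c(OCc2ccccc2)cc(OCc2ccccc2)c(Br)c1OCc1ccccc1 | intermediate
5 | sodium 5-(benzyloxy)-2-formylphenolate (not isolated) | [Na+].[O-]c1cc(OCc2ccccc2)ccc1C=O | intermediate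
6 | rac-[4-(benzyloxy)-2-hydroxyphenyl][2,4,6-tris(benzyloxy)-3-bromophenyl]methanol | OC(c1ccc(OCc2ccccc2)cc1O)c1c(OCc2ccccc2)cc(OCc2ccccc2)c(Br)c1OCc1ccccc1 | intermediate
7 | ethyl vinyl ether | C=COCC | starting material
8 | (6E)-3-(benzyloxy)-6-{[2,4,6-tris(benzyloxy)-3-bromophenyl]methylidene}cyclohexa-2,4-dien-1-one, the ortho-quinone methide (not isolated) | O=C1C=C(OCc2ccccc2)C=C/C1=C\c1c(OCc2ccccc2)cc(OCc2ccccc2)c(Br)c1OCc1ccccc1 | intermediate
9 | (2R,4R)-7-(benzyloxy)-4-[2,4,6-tris(benzyloxy)-3-bromophenyl]-2-ethoxy-3,4-dihydro-2H-chromene (2,4-cis acetal) | Brc1c(OCc2ccccc2)cc(OCc2ccccc2)c([C@@H]2C[C@H](OCC)Oc3cc(OCc4ccccc4)ccc32)c1OCc1ccccc1 | intermediate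
10 | 1-(benzyloxy)-4-bromobenzene | Brc1ccc(OCc2ccccc2)cc1 | starting material
11 | [4-(benzyloxy)phenyl]magnesium bromide (not isolated) | Br[Mg]c1ccc(OCc2ccccc2)cc1 | intermediate
12 | [4-(benzyloxy)phenyl]zinc chloride (used as a solution, together with the magnesium bromide chloride formed beside it) | Cl[Zn]c1ccc(OCc2ccccc2)cc1 | intermediate
13 | (4R)-7-(benzyloxy)-4-[2,4,6-tris(benzyloxy)-3-bromophenyl]-3,4-dihydrochromenylium ethoxytrifluoroborate (not isolated) | Brc1c(OCc2ccccc2)cc(OCc2ccccc2)c([C@@H]2CC=[O+]c3cc(OCc4ccccc4)ccc32)c1OCc1ccccc1.CCO[B-](F)(F)F | intermediate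
14 | (2S,4R)-7-(benzyloxy)-2-[4-(benzyloxy)phenyl]-4-[2,4,6-tris(benzyloxy)-3-bromophenyl]-3,4-dihydro-2H-chromene (2,4-trans) | Brc1c(OCc2ccccc2)cc(OCc2ccccc2)c([C@@H]2C[C@@H](c3ccc(OCc4ccccc4)cc3)Oc3cc(OCc4ccccc4)ccc32)c1OCc1ccccc1 | intermediate
15 | 9-phenylnonanoic acid | OC(=O)CCCCCCCCc1ccccc1 | starting material
16 | N-methoxy-N-methyl-9-phenylnonanamide | CON(C)C(=O)CCCCCCCCc1ccccc1 | intermediate
17 | {2,4,6-tris(benzyloxy)-3-[(2S,4R)-7-(benzyloxy)-2-[4-(benzyloxy)phenyl]-3,4-dihydro-2H-chromen-4-yl]phenyl}lithium (not isolated) | [Li]c1c(OCc2ccccc2)cc(OCc2ccccc2)c([C@@H]2C[C@@H](c3ccc(OCc4ccccc4)cc3)Oc3cc(OCc4ccccc4)ccc32)c1OCc1ccccc1 | intermediate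
18 | lithium 1-{2,4,6-tris(benzyloxy)-3-[(2S,4R)-7-(benzyloxy)-2-[4-(benzyloxy)phenyl]-3,4-dihydro-2H-chromen-4-yl]phenyl}-1-[methoxy(methyl)amino]-9-phenylnonan-1-olate, either configuration at the new carbon (not isolated) | [Li]OC(CCCCCCCCc1ccccc1)(N(C)OC)c1c(OCc2ccccc2)cc(OCc2ccccc2)c([C@@H]2C[C@@H](c3ccc(OCc4ccccc4)cc3)Oc3cc(OCc4ccccc4)ccc32)c1OCc1ccccc1 | intermediate
19 | 1-{2,4,6-tris(benzyloxy)-3-[(2S,4R)-7-(benzyloxy)-2-[4-(benzyloxy)phenyl]-3,4-dihydro-2H-chromen-4-yl]phenyl}-9-phenylnonan-1-one | O=C(CCCCCCCCc1ccccc1)c1c(OCc2ccccc2)cc(OCc2ccccc2)c([C@@H]2C[C@@H](c3ccc(OCc4ccccc4)cc3)Oc3cc(OCc4ccccc4)ccc32)c1OCc1ccccc1 | intermediate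
20 | (+)-myristinin D, 1-{2,4,6-trihydroxy-3-[(2S,4R)-7-hydroxy-2-(4-hydroxyphenyl)-3,4-dihydro-2H-chromen-4-yl]phenyl}-9-phenylnonan-1-one | O=C(CCCCCCCCc1ccccc1)c1c(O)cc(O)c([C@@H]2C[C@@H](c3ccc(O)cc3)Oc3cc(O)ccc32)c1O | target

**Count**

Total steps: 8. Longest linear sequence: 6 steps (1, 2, 3, 5, 7, 8); steps 4 and 6 prepare the two side reagents.

**Steps most likely to fail**

1. Step 3. The vinyl ether has no hydrogen-bond donor for two-point binding to the phosphate, so facial discrimination at C4 may be poor. An unselective background path may also open (ionisation of the very labile carbinol without the catalyst, or acetalisation of the phenol by the vinyl ether), and the product acetal may lose ethanol. Fallback, setting out from 6 and coming back at 14: stereocontrol is moved from the acid to the enol ether. Commercial trans-2-phenylcyclohexanol is converted into trans-2-phenylcyclohexyl vinyl ether F1 by vinyl transfer from vinyl acetate ([Ir(cod)Cl]2, Na2CO3, toluene, 100 °C). Carbinol 6 is then ionised with an achiral acid (diphenyl phosphate, 4 Å sieves, toluene, low temperature) in the presence of F1. The phenyl group of the auxiliary should shield one face of the enol ether in the endo transition state, so the cycloadduct (2R,4R)-7-(benzyloxy)-4-[2,4,6-tris(benzyloxy)-3-bromophenyl]-2-[(trans-2-phenylcyclohexyl)oxy]-3,4-dihydro-2H-chromene F2 should form as separable diastereomers (the auxiliary enantiomer is chosen so that C4 is R). F2 is treated as 9 is in step 5 (BF3·OEt2, 12); the auxiliary leaves as its alkoxide and the route is rejoined at 14.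

2. Step 5. The trans preference may erode; the acetal may open the wrong way (aryloxide leaving instead of ethoxide); the Lewis acid may re-ionise the product at C2 and let it drift to the cis isomer; and the cation may be intercepted by the electron-rich rings of a second molecule. Fallback, setting out from 9 and coming back at 14: C2 is set by a reagent-controlled reduction and closed by substitution with inversion. Acetal 9 is hydrolysed (aq HCl, THF) to the lactol (4R)-7-(benzyloxy)-4-[2,4,6-tris(benzyloxy)-3-bromophenyl]-3,4-dihydro-2H-chromen-2-ol F3. Its open hydroxy-aldehyde form takes up the Grignard reagent 11 (3 equiv) to give (3R)-1-[4-(benzyloxy)phenyl]-3-[4-(benzyloxy)-2-hydroxyphenyl]-3-[2,4,6-tris(benzyloxy)-3-bromophenyl]propan-1-ol F4 as both carbinol epimers. MnO2 (CH2Cl2) oxidises the benzylic alcohol to the ketone (3R)-1-[4-(benzyloxy)phenyl]-3-[4-(benzyloxy)-2-hydroxyphenyl]-3-[2,4,6-tris(benzyloxy)-3-bromophenyl]propan-1-one F5. Corey–Bakshi–Shibata reduction (the (S)-B-methyl oxazaborolidine from diphenylprolinol, C18H20BNO, with BH3·SMe2 in excess) should give the (1R,3R)-carbinol F6. Mitsunobu ring closure (PPh3, DIAD, THF, 0 °C) lets the phenol displace the activated hydroxyl with inversion, giving the (2S) centre of 14.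

3. Step 7. The hindered aryllithium may act as a base and enolise the amide (returning the debrominated arene), addition at the doubly ortho-substituted carbon may be slow, and benzyl ethers may be metalated or rearrange on warming. Fallback, setting out from 14 and coming back at 19: the acyl group is brought in at the aldehyde oxidation level. Amide 16 is reduced (i-Bu2AlH, THF, −78 °C) to 9-phenylnonanal F7. The aryllithium 17, made as in step 7, adds to F7 at −78 °C to give the secondary alcohol 1-{2,4,6-tris(benzyloxy)-3-[(2S,4R)-7-(benzyloxy)-2-[4-(benzyloxy)phenyl]-3,4-dihydro-2H-chromen-4-yl]phenyl}-9-phenylnonan-1-ol F8 as both carbinol epimers. Dess–Martin periodinane (CH2Cl2, NaHCO3) oxidises F8 to ketone 19.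

**Further compounds**

F1 | step 3 | trans-2-phenylcyclohexyl vinyl ether (one enantiomer; hand of the auxiliary not drawn here or in F2) | C=COC1CCCCC1c1ccccc1
F2 | step 3 | (2R,4R)-7-(benzyloxy)-4-[2,4,6-tris(benzyloxy)-3-bromophenyl]-2-[(trans-2-phenylcyclohexyl)oxy]-3,4-dihydro-2H-chromene | Brc1c(OCc2ccccc2)cc(OCc2ccccc2)c([C@@H]2C[C@H](OC3CCCCC3c3ccccc3)Oc3cc(OCc4ccccc4)ccc32)c1OCc1ccccc1
F3 | step 5 | (4R)-7-(benzyloxy)-4-[2,4,6-tris(benzyloxy)-3-bromophenyl]-3,4-dihydro-2H-chromen-2-ol (anomeric mixture) | Brc1c(OCc2ccccc2)cc(OCc2ccccc2)c([C@@H]2CC(O)Oc3cc(OCc4ccccc4)ccc32)c1OCc1ccccc1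
F4 | step 5 | (3R)-1-[4-(benzyloxy)phenyl]-3-[4-(benzyloxy)-2-hydroxyphenyl]-3-[2,4,6-tris(benzyloxy)-3-bromophenyl]propan-1-ol (both C1 epimers) | Brc1c(OCc2ccccc2)cc(OCc2ccccc2)c([C@H](CC(O)c2ccc(OCc3ccccc3)cc2)c2ccc(OCc3ccccc3)cc2O)c1OCc1ccccc1
F5 | step 5 | (3R)-1-[4-(benzyloxy)phenyl]-3-[4-(benzyloxy)-2-hydroxyphenyl]-3-[2,4,6-tris(benzyloxy)-3-bromophenyl]propan-1-one | Brc1c(OCc2ccccc2)cc(OCc2ccccc2)c([C@H](CC(=O)c2ccc(OCc3ccccc3)cc2)c2ccc(OCc3ccccc3)cc2O)c1OCc1ccccc1
F6 | step 5 | (1R,3R)-1-[4-(benzyloxy)phenyl]-3-[4-(benzyloxy)-2-hydroxyphenyl]-3-[2,4,6-tris(benzyloxy)-3-bromophenyl]propan-1-ol | Brc1c(OCc2ccccc2)cc(OCc2ccccc2)c([C@H](C[C@@H](O)c2ccc(OCc3ccccc3)cc2)c2ccc(OCc3ccccc3)cc2O)c1OCc1ccccc1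
F7 | step 7 | 9-phenylnonanal | O=CCCCCCCCCc1ccccc1
F8 | step 7 | 1-{2,4,6-tris(benzyloxy)-3-[(2S,4R)-7-(benzyloxy)-2-[4-(benzyloxy)phenyl]-3,4-dihydro-2H-chromen-4-yl]phenyl}-9-phenylnonan-1-ol (both carbinol epimers) | OC(CCCCCCCCc1ccccc1)c1c(OCc2ccccc2)cc(OCc2ccccc2)c([C@@H]2C[C@@H](c3ccc(OCc4ccccc4)cc3)Oc3cc(OCc4ccccc4)ccc32)c1OCc1ccccc1
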